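(The numbers of this flask come from no measurement; no experiment stands behind them.)

There were 4 questions about one moment of this flask, and I wanted one number to answer them.

    solid substrate ⇌ starting material, rate k1*(cs1 - [starting material]) while solid is left; crystals form when [starting material] > cs1 (cs1 = 12 mM, k1 = 0.00373 min⁻¹)
    complex ⇌ enzyme + product (K2 = 0.038 M, k2 = 15.7 min⁻¹)
    starting material + enzyme ⇌ complex (K3 = 140 L mol⁻¹, k3 = 44800 L mol⁻¹ min⁻¹)

solid substrate 0.020 M; enzyme 20 µM

- given per volume of solution although it is solid: solid substrate
- at the start none of the solid substrate is in solution
- what has only dissolved of solid substrate counts as not reacted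
- charge of solid substrate (flask): 0.020 M

1. the form that holds most of the catalyst when 50% of the solid substrate are converted (what has only dissolved counts as not reacted) (complex / enzyme)
2. its share of the catalyst then
3. factor on the rate of making product when 50% of the solid substrate are converted (what has only dissolved counts as not reacted) if enzyme is charged twice over
4. factor on the rate when 50% of the solid substrate are converted (what has only dissolved counts as not reacted) if enzyme is charged at 2.0 µM instead

**The number.** I called the dissolved starting material S. Complex is lost by both routes, so complex and enzyme stand equal when S reaches the Michaelis level M = 7.49 mM. Dilute S is therefore cleared with the coefficient 0.0419 min⁻¹, while the solid supplies it with 0.00373 min⁻¹. Their quotient is D = 11.2, the pull of the enzyme over the push of the solid.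

**Reading it.** D is larger than 1, so in this flask I took dissolution as the rate-limiting step. Setting supply equal to clearing gave S = 0.981 mM, which is the solubility over 1 + D.

**The drift.** One number was not enough: that S ignores the product pushing back. At 50% conversion the product stands at 10.0 mM, and the overall equilibrium constant 5.32 puts the floor of S at F = 1.88 mM, which is more than that S. The enzyme clears S − F, so, keeping the dilute coefficient, I put S at 2.71 mM, the weighted mean of solubility and floor.

**My answers.** The resting state is enzyme, with a share M/(M + S) of 73.5%. The rate, the turnover constant of complex times the enzyme charge times (S − F)/(M + S), came to 25.5 µM min⁻¹. Doubling the enzyme doubles D, and I put S at 2.31 mM, a factor 1.08. At 2.0 µM, D is 1.12 and I put S at 6.65 mM, a factor 0.416.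

**The forecast.** It gave enzyme at 71.9%, a factor 1.05 for twice the enzyme, “since dissolution limits”, and a factor 0.436 for 2.0 µM.

**The flask.** It gave enzyme at 71.9%, with factors 1.05 and 0.437. Its rate at that conversion, reached after 5.62 h, was 28.8 µM min⁻¹, against my 25.5 µM min⁻¹. With the same D, at 0.7 of the charge converted, the floor is 2.63 mM and I put S at 3.40 mM, so I got a rate factor of 0.869. The flask gave a factor of 0.92 after 8.03 h.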